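We want to know which of larch and cedar ends with more G, and we judge it from how fast J is used and how that rate falls away.

| flask | J | temperature | remark | time |
|---|---|---|---|---|
| gamma | 0.011 M | 10 °C | run made earlier |  |
| beta | 0.015 M | 21 °C | run made earlier |  |
| theta | 0.018 M | 10 °C | run made earlier |  |
| larch | 0.017 M |  | at 25 °C until 3.0 min, from then on at 5 °C | 10 min |
| cedar | 0.012 M |  | at 5 °C throughout | 10 min |

| run | time / min | G / % | J / % |
|---|---|---|---|
| gamma | 0.833 | 16.1 | 50.0 |
| gamma | 3.00 | 33.6 | 14.8 |
| gamma | 5.00 | 39.6 | 7.5 |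
| gamma | 8.00 | 42.8 | 2.6 |
| gamma | 10.0 | 43.0 | 1.3 |
| beta | 1.00 | 36.2 | 13.9 |
| beta | 2.00 | 44.4 | 3.6 |
| beta | 3.00 | 45.4 | 1.4 |
| beta | 4.00 | 46.9 | 0.7 |
| beta | 5.00 | 47.1 | 0.6 |
| theta | 2.00 | 23.0 | 17.5 |
| theta | 4.00 | 30.0 | 5.8 |
| theta | 6.00 | 31.4 | 1.4 |
| theta | 8.00 | 32.4 | 1.3 |
| theta | 10.0 | 31.5 | 0.6 |

(readings scatter by 0.5 percentage points)

* which of the two ends with the higher amount of G, in percent of the J charged ("neither" if they lie within 2 percentage points) (larch / cedar / neither)
* G at the end, in percent of the J charged, larch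
* G at the end, in percent of the J charged, cedar



In these runs J goes faster early and at high charge, so we write its specific rate as k times the sum of one and [J]/[J]×, with G coming from the term in k. Here [J]× is the crossover concentration, where the first-order and second-order terms use J equally. G formed over J used at the mean [J] of the first window gives 0.00392 M in gamma and 0.00409 M in theta, so we take 0.00400 M at 10 °C. Beta gives 0.00620 M at 21 °C. The tails give k: 0.348 /min in gamma and 1.35 /min in beta.

Carrying both logarithmically in temperature, larch at 25 °C has k = 2.21 /min, and its charge of J over [J]× is r = 2.34. It starts at 7.38 /min, and falling [J] slows it by the factor 3.34. By 3.0 min we reckon 0.0392% of the J left in larch, which is hardly any, so cooling acts on little.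

Cedar has k = 0.188 /min and r = 3.66. It starts at 0.876 /min, slows by the factor 4.66, and keeps 3.73% unused at 10 min.

Gamma and theta differ in charge, so their ends give G falling as r to the power 0.632. That rule gives 46.6% for beta, which read 47.1%. We reckon 47.6% for larch and, less the unused J, 32.2% for cedar.

The forecast says larch, with 48.5% and 31%; of larch it says “J is essentially consumed within 3 min, so cooling hardly matters”.

    J → G (k = 0.0248 /s, Ea = 77.0 kJ/mol)
    2 J → Q (k = 1.57 /M/s, Ea = 51.0 kJ/mol)
    J + Q → Z (k = 1.41 /M/s, Ea = 51.0 kJ/mol)
    Q → D (k = 0.00115 /s, Ea = 79.0 kJ/mol)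
    J + G → X (k = 0.187 /M/s, Ea = 48.0 kJ/mol)
    (constants at 25 °C)

The flasks end at 47.0% for larch and 34.9% for cedar, so larch leads. Larch held J 0.173% at 3.00 min, and its second temperature makes no difference. Cedar kept 3.9% of its J at 10.0 min. A flask like cedar kept at 20 °C has [J]× = 0.00596 M, so r = 2.01, and the rule gives 52.3%. That flask ended at 51.1%.

(All runs come from a simulation for substances that don't exist, and the scatter is random.)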